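Wednesday's run holds less starting material than target at 2.50 h, 0% against 19.1%. So by these readings about 80.9% of the starting material, the limiting reagent at 0.010 M against 0.018 M of partner, stands in some form that the readings don't show.

| flask | starting material | partner | protic impurity | remark | time |
|---|---|---|---|---|---|
| Wednesday's | 0.010 M | 0.018 M | 10 mM | run made earlier |  |
| Friday's | 0.010 M | 0.018 M | 20 mM | run made earlier |  |
| delta | 0.010 M | 0.0180 M (fed, over 25 h) | 10.0 mM | all else is in the flask from the start; the feed brings no volume worth counting | 2.5 d |
| alpha | 0.010 M (fed, over 25 h) | 0.0180 M | 10.0 mM | all else is in the flask from the start; the feed brings no volume worth counting | 2.5 d |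
| zeta | 0.010 M (fed, over 2.5 h) | 0.0180 M | 10.0 mM | all else is in the flask from the start; the feed brings no volume worth counting | 2.5 d |
| eta | 0.010 M | 0.0180 M | 10.0 mM | everything together at the start | 2.5 d |

| run | time / h | target / % | starting material / % |
|---|---|---|---|
| Wednesday's | 2.50 | 19.1 | 0 |
| Wednesday's | 8.00 | 37.4 | 0 |
| Wednesday's | 12.0 | 40.9 | 1.9 |
| Wednesday's | 20.0 | 39.8 | 0 |
| Wednesday's | 30.0 | 38.7 | 0.2 |
| Wednesday's | 40.0 | 40.4 | 0 |
| Friday's | 2.00 | 13.8 | 0.7 |
| Friday's | 4.00 | 25.8 | 1.0 |
| Friday's | 6.00 | 32.2 | 0 |
| Friday's | 8.00 | 35.4 | 0 |
| Friday's | 10.0 | 37.5 | 3.1 |
| Friday's | 12.0 | 37.4 | 0 |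

(readings scatter by 1 percentage point)

1. the flask with the highest amount of target, in percent of the starting material charged ("all alike" if they lie within 1.5 percentage points) (delta / alpha / zeta / eta / all alike)
2. final target, as a percentage of the starting material charged, in delta
3. final target, as a percentage of the starting material charged, in alpha
4. final target, as a percentage of the starting material charged, in zeta
5. final target, as a percentage of the starting material charged, in eta

Does this unseen form reach target? Wednesday's target levels off near 39.8%, so about 60.2% of the charge goes elsewhere.

Is protic impurity the thief? At 12.0 h, Friday's reading, with doubled impurity, lies 3.5 percentage points below Wednesday's, less than that loss, so I look further.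

What sets the pace? Target rises with a rate constant k of about 0.261 h⁻¹, read from the first Wednesday reading against the level. The runs can't say whose clock this is. I assume that partner becomes ready at this pace, and that the waiting form of starting material is lost to itself, so that the loss grows with how much waits at once.

Then I carry one quantity. In alpha it is 11.8: the arrival ratio S, partner made ready per hour at the start over starting material arriving per hour. Zeta has 1.18. Eta repeats Wednesday's recipe. Friday's run reads 0.7% of starting material at 2.00 h, so I take that time as a rough arrival time, which gives eta an estimated S of 0.941. In delta the feed supplies partner more slowly than k does in a full charge, so I count the feed rate for partner, and with the same arrival time I estimate S at 0.144. I commit to the order alpha, zeta, eta, delta, with eta near Wednesday's level.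

The forecast picks alpha, with 32% in delta, 78% in alpha, 57% in zeta and 40% in eta, reasoning that “slow feeding of starting material helps”.

The flasks give 81.1% in alpha, 51.6% in zeta, 38.8% in eta and 13.6% in delta, so alpha leads.

    starting material → open intermediate (k = 2.40 h⁻¹)
    partner → second intermediate (k = 0.280 h⁻¹)
    open intermediate + second intermediate ⇌ target (K = 550 M⁻¹, k = 47.0 M⁻¹ h⁻¹)
    2 open intermediate → homo product (k = 46.0 M⁻¹ h⁻¹)
    starting material + protic impurity → quenched substrate (k = 31.0 M⁻¹ h⁻¹)
    crystals ⇌ target, rate k6*(cs6 - [target]) while solid is left; crystals form when [target] > cs6 (solubility = 0.160 mM, k = 2.80 h⁻¹)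

Homo product holds 75.4% of the starting material in delta, against 50.1% in eta and 37.3% in zeta. Target follows S down the line, from 11.8 in alpha to 0.144 in delta.

A neighbour of delta has 0.0025 M of starting material, which by the same estimate lifts S to 0.576. That is closer to eta's 0.941 than to delta's 0.144, so I expect target near eta's. The neighbour gives 36.0%.

The data stem from a simulated flask with constants of no real substance.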